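In the maple run at −30 °C, 81.8% of the substrate was gone by 1500 min, yet target, free or bound forms counted, stood at 41.1%. That gives 1.99, my cost c: substrate lost per target counted. The elm run read 2.01 at 1500 min, and maple's first reading, at 300 min, was already 2.06. So in these cold runs a second substrate left with each target from the earliest reading on, into a form the substrate reading does not see.

| flask | substrate | reagent | temperature | remark | time |
|---|---|---|---|---|---|
| maple | 20 mM | 42 mM | −30 °C | run made earlier |  |
| larch | 20 mM | 66 mM | 0 °C | run made earlier |  |
| elm | 30 mM | 30 mM | −30 °C | run made earlier |  |
| north-east | 20 mM | 30.0 mM | 25 °C |  | 80 min |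
| north-west | 20 mM | 30.0 mM | 0 °C |  | 80 min |
| south | 20 mM | 30.0 mM |  | at 25 °C until 15 min, from then on at −25 °C | 80 min |
| south-west | 20 mM | 30.0 mM | −25 °C |  | 80 min |

- maple (time / min: target / %, substrate / %): 300: 15.2, 68.7; 600: 25.4, 48.3; 900: 33.0, 35.1; 1200: 37.8, 25.8; 1500: 41.1, 18.2
- larch (time / min: target / %, substrate / %): 60.0: 35.0, 32.9; 150: 50.7, 10.8; 180: 53.2, 9.0; 300: 59.3, 4.9
- elm (time / min: target / %, substrate / %): 120: 4.6, 89.9; 360: 13.3, 73.0; 600: 19.9, 61.2; 900: 25.8, 49.4; 1500: 33.3, 33.2

(each reading ± 0.3 percentage points)

- the best flask by amount of target, in percent of the substrate charged; "all alike" if 1.5 percentage points covers them all (north-east / north-west / south / south-west / all alike)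
- amount of target at the end, in percent of the substrate charged, north-east
- amount of target at the end, in percent of the substrate charged, north-west
- amount of target at the end, in percent of the substrate charged, south
- amount of target at the end, in percent of the substrate charged, south-west

- a reading or a percentage of target counts all its forms, free or not
- a reading of substrate is of its free form alone

I took the flask south in slow motion, with substrate as the limiting reagent at 20 mM against 30.0 mM of reagent. In the first instants of south at 25 °C, substrate and reagent make target, which I read as the rate-limiting step, and each new target can catch a free substrate.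

The larch run showed how c behaves at a warmer temperature. At 0 °C it fell from 1.92 at 60.0 min to 1.60 at 300 min, as free substrate came down to 4.9%. With 32.9% of free substrate, larch's reading of 1.92 stood lower than maple's 1.97 with 35.1% at 900 min, though the two runs differ in reagent as well as temperature. From that small gap between readings I expected south, warmer still in its first stage, to stand below the cold c when it reached 15 min.

The end of south comes after the change to −25 °C. Target per minute and per mM of reagent, from the first readings, was 7.33 times larger in larch at 0 °C than in maple at −30 °C. So I expected cold south to make target slowly while its free substrate went on being parked, with c climbing back to the cold value. I committed to a relation: at the end of south, target equals substrate lost divided by c.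

The forecast put north-east first, with 56% (51% to 62%) there, 24% in north-west, 25% (22% to 28%) in south and 5.1% in south-west, saying: "South reaches about 23% in the hot phase, then adds about 2%."

North-east gave 52.8%, north-west 25.2%, south 26.1% and south-west 5.30%, so north-east was the best flask.

    substrate + reagent ⇌ target (K = 140 M⁻¹, k = 47.0 M⁻¹ h⁻¹, Ea = 43.0 kJ mol⁻¹, ΔH = −58.0 kJ mol⁻¹)
    substrate + reagent ⇌ isomer of the product (K = 74.0 M⁻¹, k = 0.620 M⁻¹ h⁻¹, Ea = 75.0 kJ mol⁻¹, ΔH = 47.0 kJ mol⁻¹)
    substrate + target ⇌ idle adduct, settled at all times (K = 200 M⁻¹, ΔH = −53.0 kJ mol⁻¹)
    2 reagent → homo dimer (k = 0.640 M⁻¹ h⁻¹, Ea = 75.0 kJ mol⁻¹)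
    (constants at 25 °C)

South ended with 52.3% of its substrate converted, what is parked as idle adduct counted in. Divided by c, that is 26.3%, beside the 26.1% of target. The neighbour that is the same flask south left until 5.0 h held 37.2% of free substrate, so c gives 31.5%, and its target stood at 31.4%.

The earlier runs and the new flask stem from a simulated flask on assumed constants, noise included.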